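The constants are hidden, so what can still be said about these flasks? Follow one E. The steps proposed give it two ways out: it joins Q as G and may leave as Z, or it meets another E and leaves as J. Once E has run down and G, X and D have given up the E they hold, the percent of Z is the chance that an E took the first way, its selectivity for Z, and that chance can be read without a constant.

| setting | teal | blue | gamma | alpha | delta | epsilon | zeta |
|---|---|---|---|---|---|---|---|
| E | 0.20 mM | 0.20 mM | 0.20 mM | 0.20 mM | 0.20 mM | 0.20 mM | 0.20 mM |
| Q | 2.9 µM | 21 µM | 5.0 µM | 8.0 µM | 12 µM | 15 µM | 25 µM |
| remark | run made earlier | run made earlier |  |  |  |  |  |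
| time |  |  | 4.0 min | 4.0 min | 4.0 min | 4.0 min | 4.0 min |

- teal (time / min: Z / %, E / %): 0.417: 8.6, 11.2; 0.833: 11.6, 4.9; 1.33: 14.2, 1.3; 1.50: 14.1, 1.7; 2.00: 16.6, 0.5; 2.50: 15.6, 0; 3.00: 17.5, 1.0
- blue (time / min: Z / %, E / %): 0.417: 29.5, 4.7; 0.833: 38.7, 0.8; 1.33: 38.7, 0; 1.50: 38.0, 0; 2.00: 37.1, 0; 2.50: 39.2, 0; 3.00: 38.1, 0

(each reading ± 1 percentage point)

- a species is counted by the E in it: one D or J counts as two
- what was read earlier has a scatter of 1 percentage point, one standard deviation
- what may be going on: G <-> X; X -> Q + Z; 2 X <-> D; E + Q <-> G; 2 E -> J
- "hardly changes" means that all values lie within two and a half points (for a concentration: within two and a half percent of the largest)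

1. amount of Z at the end, in percent of the E charged for gamma, alpha, delta, epsilon, zeta, in this order
2. how the row runs (rises, then falls / rises all the way / hardly changes / falls, then rises / falls all the way)

Has E run down in time? At 3.00 min teal reads E 1.0% and blue reads 0%, against a scatter of 1 percentage point, and the row is taken later, at 4.0 min. So the row asks for plateaus.

What are the plateaus so far? The last 3 Z readings of teal average 16.6%, and the last 5 of blue average 38.2%. E is charged at 0.20 mM in the runs and in the row, so cQ is what differs.

Does the chance grow in step with cQ? No. Blue has 7.24 times the cQ of teal but 2.30 times the Z. Z made per Q charged is 3.64 in blue, less than the 11.4 in teal.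

Then what do you carry to the next flask? The plateau exponent, the rise of ln(plateau Z) per unit rise of ln(cQ) at fixed charge of E, 0.422. It costs two plateaus and no constant.

Two points fit any line, so what entitles you to it? Nothing proves the exponent constant. But 4 flasks of the row lie inside the range of cQ already run, and zeta, at 25 µM, lies a little beyond blue's 21 µM, so for zeta the line is carried past the runs.

Your row, then? Multiplying teal's plateau by (cQ over teal's cQ) raised to the exponent, I commit to 20.9%, 25.4%, 30.2%, 33.2% and 41.1%, rising from each flask to the next.

The forecast gives 22%, 26%, 31%, 33.5% and 40%, and says the row rises all the way: “The yield should keep rising and flatten, roughly as Q^0.4.” My row lies below it at gamma and above it at zeta.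

The flasks give 20.9%, 25.6%, 30.4%, 33.4% and 41.4%, and the row rises all the way.

    G ⇌ X (K = 0.950, k = 7.51 /s)
    X → Q + Z (k = 1.58 /s)
    2 X ⇌ D, settled at all times (K = 2.29 × 10⁶ /M)
    E + Q ⇌ G (K = 37100 /M, k = 12200 /M/s)
    2 E → J (k = 573 /M/s)

Zeta at 4.00 min holds E 0%, Z 41.4% and J 58.6%, so the E charged stands at the two exits of the fork. Carried from gamma's 20.9% with the exponent 0.422, zeta comes to 41.2%, against the 41.4% it gives. Carried the same way, epsilon comes to 33.2%, against the 33.4% it gives.

The readings stem from a simulated flask on assumed constants; noise was put on by code.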